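**Plan**
- Retrosynthesis: the galloyl ester at A-C3–O is cut first, then A-C4–A-C4a (epoxide–arene closure), then the A-C2–O aryl ether, then the oxirane and the vinyl–carbinol bond back to a C7 aldehyde. Last, the benzotropolone is cut into (−)-epicatechin and 2,3,4-trihydroxybenzaldehyde.
- Forward: an oxidative annulation builds the seven-membered ring on the catechol ring of epicatechin, whose chroman becomes chroman B on C1. After protection, the C7 aldehyde is carried to vinyl carbinol, epoxy alcohol and aryl ether. The dihydropyran of chroman A (on C7) is the last ring formed, followed by esterification and one hydrogenolysis.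
- Enabling feature: A-C4 is an unsubstituted CH2 bonded to the phloroglucinol-type carbon A-C4a, and A-C3 carries the only oxygen that must be acylated. A terminal epoxide opened by the symmetric 3,5-dibenzyloxyphenyl ether on A-C2 therefore closes ring A's pyran and frees that one hydroxyl.
- Stereochemistry: B-C2 and B-C3 come from (−)-epicatechin. A-C3 comes from a Sharpless kinetic-resolution epoxidation with L-(+)-tartrate. A-C2 comes from the same resolution followed by Mitsunobu inversion. The ring closure touches no stereocentre.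

Key step: step 7

Assumption: positions follow benzo[7]annulene numbering (C5 carbonyl, C6 hydroxyl, chroman A on C7, chroman B on C1), and both chromans are (2R,3R), 2,3-cis, as read from the target SMILES. Compounds 1, 2, 7, 10 and 13 are taken as purchasable.

**Step 1**
Reactants: 1 (−)-epicatechin; 2 2,3,4-trihydroxybenzaldehyde
Product: 4 3,4,6-trihydroxy-5-oxo-1-[(2R,3R)-3,5,7-trihydroxychroman-2-yl]-5H-benzo[7]annulene-7-carbaldehyde, via epicatechin o-quinone 3 (not isolated)
Conditions: NaIO4 (3 equiv, slow addition), 2 in excess, acetone/aq. phosphate buffer pH 5, 0 °C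
Reagents that add atoms: none
Why: Periodate oxidises the catechol ring of 1 to quinone 3, which is attacked by C5 of 2 (ortho and para to hydroxyls, meta to the formyl group); re-oxidation, intramolecular carbonyl addition and loss of C4 of 2 as CO2 (the oxidative catechol–pyrogallol benzotropolone annulation of the purpurogallin/theaflavin type) should place the formyl-bearing carbon at C7 next to the tropolone hydroxyl, while the two chroman stereocentres of 1 are not involved.

**Step 2**
Reactants: 4 benzotropolone aldehyde hexaol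
Product: 5 3,4,6-tris(benzyloxy)-1-[(2R,3R)-5,7-bis(benzyloxy)-3-hydroxychroman-2-yl]-5-oxo-5H-benzo[7]annulene-7-carbaldehyde
Conditions: BnBr (7 equiv), K2CO3, DMF, 0 °C to rt
Reagents that add atoms: benzyl bromide, BrCc1ccccc1
Why: Williamson etherification with a carbonate base should alkylate only the five acidic phenolic and tropolone hydroxyls and leave the secondary B-C3 alcohol, and the benzo fusion fixes the tropolone as the 5-oxo tautomer so that the 6-benzyl ether is the expected product.

**Step 3**
Reactants: 5 pentabenzyl ether with free B-C3 hydroxyl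
Product: 6 benzyl (2R,3R)-5,7-bis(benzyloxy)-2-[3,4,6-tris(benzyloxy)-7-formyl-5-oxo-5H-benzo[7]annulen-1-yl]chroman-3-yl carbonate
Conditions: CbzCl, 4-(dimethylamino)pyridine (DMAP, 3 equiv), CH2Cl2, 0 °C to rt
Reagents that add atoms: benzyl chloroformate, O=C(Cl)OCc1ccccc1
Why: DMAP-mediated acyl transfer protects the hindered secondary alcohol without generating an alkoxide that could attack the non-enolisable aldehyde or the activated tropolone ether, and the benzyl carbonate is chosen because it falls in the final hydrogenolysis.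

**Step 4**
Reactants: 6 carbonate-protected aldehyde; 7 vinylmagnesium bromide
Product: 8 allylic alcohol in which C7 carries CH(OH)CH=CH2, both carbinol epimers
Conditions: THF, −78 °C; then aq. NH4Cl
Reagents that add atoms: none
Why: Grignard 1,2-addition should occur at the aldehyde, by far the most electrophilic carbonyl, while the carbonate and the vinylogous ester of the tropolone ether are inert at −78 °C; the remote stereocentres give no control, so both carbinol epimers are expected and step 5 separates them.

**Step 5**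
Reactants: 8 allylic alcohol (epimer mixture)
Product: 9 anti epoxy alcohol in which C7 carries (S)-CH(OH)–[(R)-oxiran-2-yl]
Conditions: Ti(OiPr)4 (0.5 equiv), diisopropyl L-(+)-tartrate (0.6 equiv), t-BuOOH (0.6 equiv), 4 Å MS, CH2Cl2, −20 °C
Reagents that add atoms: tert-butyl hydroperoxide, CC(C)(C)OO
Why: In the Sharpless kinetic resolution the L-(+)-tartrate catalyst epoxidises only the (R)-carbinol epimer of this aryl vinyl carbinol, from the face that gives the erythro (anti) product with an (R) oxirane carbon, so A-C3 and the carbinol centre are set together by the reagent; the (S)-epimer of 8 stays unchanged and is removed by chromatography, so at most half of 8 is converted.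

**Step 6**
Reactants: 9 anti epoxy alcohol; 10 3,5-bis(benzyloxy)phenol
Product: 11 syn aryloxy epoxide in which C7 carries (R)-CH[O-3,5-bis(benzyloxy)phenyl]–[(R)-oxiran-2-yl]
Conditions: PPh3, DIAD, THF, 0 °C to rt
Reagents that add atoms: none
Why: Mitsunobu etherification displaces the activated carbinol oxygen by the phenol with clean SN2 inversion, turning the (S) carbinol into the (R) aryl ether that is A-C2; the electron-poor tropone ring disfavours ionisation and the oxirane is inert under these neutral conditions.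

**Step 7**
Reactants: 11 syn aryloxy epoxide
Product: 12 chroman-3-ol in which C7 carries (2R,3R)-5,7-bis(benzyloxy)-3-hydroxychroman-2-yl (A-C3 hydroxyl is the only free one)
Conditions: (CF3)2CHOH (HFIP)/CH2Cl2 (4:1), 0.005 M, 0 °C to rt
Reagents that add atoms: none
Why: Hydrogen-bond activation of the oxirane oxygen by HFIP lets the 3,5-dibenzyloxyphenyl ether, a ring as nucleophilic as a phloroglucinol triether, attack the terminal CH2 through the carbon ortho to the ether oxygen and para to a benzyloxy group in an SN2-like Friedel–Crafts alkylation, followed by rearomatisation; the closest known reaction is the acid- or fluorinated-alcohol-promoted cyclisation of aryl glycidyl ethers to chroman-3-ols. The dihydropyran ring of chroman A closes in the 6-endo mode with respect to the epoxide, forming A-C4–A-C4a and releasing the A-C3 hydroxyl. No stereocentre is created: the A-C2–O and A-C3–O bonds stay intact, so the (R,R) syn arrangement fixed in steps 5 and 6 becomes the 2,3-cis chroman. The step needs 6-endo over 5-exo opening, which is secured by attack at the unhindered primary carbon while the internal carbon is shielded by the branched A-C2; the two ortho positions of the symmetric ring are equivalent, so only one regioisomer can form. It also needs the A-C2–OAr bond not to ionise, which the electron-poor tropone ring next to it ensures, and high dilution keeps the remote chroman B ring from intermolecular alkylation.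

**Step 8**
Reactants: 12 chroman-3-ol; 13 3,4,5-tris(benzyloxy)benzoic acid
Product: 14 perbenzylated target, the A-C3 3,4,5-tris(benzyloxy)benzoate of 12
Conditions: DCC, DMAP (cat.), CH2Cl2, rt
Reagents that add atoms: none
Why: Steglich esterification acylates the single free hydroxyl of 12, an axial flavan-3-ol hydroxyl of the kind routinely galloylated with this acid, and no stereocentre is touched.

**Step 9**
Reactants: 14 perbenzylated target
Product: 15 target CNP0125877.1
Conditions: H2 (1 atm), Pd(OH)2/C, THF/MeOH, rt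
Reagents that add atoms: none
Why: Catalytic hydrogenolysis should cleave the ten benzyl ethers and the benzyl carbonate (which loses CO2) in one operation, while the gallate ester, the chroman C2–O bonds and the benzotropolone are expected to survive these mild conditions.

**Compound list**
1 | (−)-epicatechin, (2R,3R)-2-(3,4-dihydroxyphenyl)chroman-3,5,7-triol | O[C@@H]1Cc2c(O)cc(O)cc2O[C@@H]1c1ccc(O)c(O)c1 | starting material
2 | 2,3,4-trihydroxybenzaldehyde | O=Cc1ccc(O)c(O)c1O | starting material
3 | epicatechin o-quinone, 4-[(2R,3R)-3,5,7-trihydroxychroman-2-yl]cyclohexa-3,5-diene-1,2-dione | O[C@@H]1Cc2c(O)cc(O)cc2O[C@@H]1C1=CC(=O)C(=O)C=C1 | intermediate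
4 | 3,4,6-trihydroxy-5-oxo-1-[(2R,3R)-3,5,7-trihydroxychroman-2-yl]-5H-benzo[7]annulene-7-carbaldehyde | O=Cc1ccc2c([C@H]3Oc4cc(O)cc(O)c4C[C@H]3O)cc(O)c(O)c2c(=O)c1O | intermediate
5 | 3,4,6-tris(benzyloxy)-1-[(2R,3R)-5,7-bis(benzyloxy)-3-hydroxychroman-2-yl]-5-oxo-5H-benzo[7]annulene-7-carbaldehyde | O=Cc1ccc2c([C@H]3Oc4cc(OCc5ccccc5)cc(OCc5ccccc5)c4C[C@H]3O)cc(OCc5ccccc5)c(OCc5ccccc5)c2c(=O)c1OCc5ccccc5 | intermediate
6 | benzyl (2R,3R)-5,7-bis(benzyloxy)-2-[3,4,6-tris(benzyloxy)-7-formyl-5-oxo-5H-benzo[7]annulen-1-yl]chroman-3-yl carbonate | O=Cc1ccc2c([C@H]3Oc4cc(OCc5ccccc5)cc(OCc5ccccc5)c4C[C@H]3OC(=O)OCc5ccccc5)cc(OCc5ccccc5)c(OCc5ccccc5)c2c(=O)c1OCc5ccccc5 | intermediate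
7 | vinylmagnesium bromide | C=C[Mg]Br | starting material
8 | allylic alcohol, 6 with C7–CH(OH)CH=CH2 in place of CHO, both carbinol epimers | C=CC(O)c1ccc2c([C@H]3Oc4cc(OCc5ccccc5)cc(OCc5ccccc5)c4C[C@H]3OC(=O)OCc5ccccc5)cc(OCc5ccccc5)c(OCc5ccccc5)c2c(=O)c1OCc5ccccc5 | intermediate
9 | anti epoxy alcohol, C7–(S)-CH(OH)–[(R)-oxiran-2-yl] | O[C@H]([C@H]1CO1)c1ccc2c([C@H]3Oc4cc(OCc5ccccc5)cc(OCc5ccccc5)c4C[C@H]3OC(=O)OCc5ccccc5)cc(OCc5ccccc5)c(OCc5ccccc5)c2c(=O)c1OCc5ccccc5 | intermediate
10 | 3,5-bis(benzyloxy)phenol | Oc1cc(OCc2ccccc2)cc(OCc2ccccc2)c1 | starting material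
11 | syn aryloxy epoxide, C7–(R)-CH[O-3,5-bis(benzyloxy)phenyl]–[(R)-oxiran-2-yl] | O(c1cc(OCc5ccccc5)cc(OCc5ccccc5)c1)[C@@H]([C@H]1CO1)c1ccc2c([C@H]3Oc4cc(OCc5ccccc5)cc(OCc5ccccc5)c4C[C@H]3OC(=O)OCc5ccccc5)cc(OCc5ccccc5)c(OCc5ccccc5)c2c(=O)c1OCc5ccccc5 | intermediate
12 | chroman-3-ol, C7–[(2R,3R)-5,7-bis(benzyloxy)-3-hydroxychroman-2-yl], B-C3 benzyl carbonate retained | O[C@@H]1Cc2c(OCc5ccccc5)cc(OCc5ccccc5)cc2O[C@@H]1c1ccc2c([C@H]3Oc4cc(OCc5ccccc5)cc(OCc5ccccc5)c4C[C@H]3OC(=O)OCc5ccccc5)cc(OCc5ccccc5)c(OCc5ccccc5)c2c(=O)c1OCc5ccccc5 | intermediate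
13 | 3,4,5-tris(benzyloxy)benzoic acid | O=C(O)c1cc(OCc2ccccc2)c(OCc2ccccc2)c(OCc2ccccc2)c1 | starting material
14 | perbenzylated target, A-C3 3,4,5-tris(benzyloxy)benzoate of 12 | O=C(O[C@@H]1Cc2c(OCc5ccccc5)cc(OCc5ccccc5)cc2O[C@@H]1c1ccc2c([C@H]3Oc4cc(OCc5ccccc5)cc(OCc5ccccc5)c4C[C@H]3OC(=O)OCc5ccccc5)cc(OCc5ccccc5)c(OCc5ccccc5)c2c(=O)c1OCc5ccccc5)c1cc(OCc5ccccc5)c(OCc5ccccc5)c(OCc5ccccc5)c1 | intermediate
15 | CNP0125877.1 | O=C(O[C@@H]1Cc2c(O)cc(O)cc2O[C@@H]1c1ccc2c([C@H]3Oc4cc(O)cc(O)c4C[C@H]3O)cc(O)c(O)c2c(=O)c1O)c1cc(O)c(O)c(O)c1 | target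

**Step count**
Total: 9 steps. Longest linear sequence: 9 steps (1 → 15); 2, 7, 10 and 13 enter as purchased.

**Steps most likely to fail**

Step 1. The formyl-substituted pyrogallol has its activating hydroxyls conjugated to the aldehyde, so it may add too slowly to the quinone, which would then be consumed by self-condensation of epicatechin. The fallback carries the C7 carbon at the methyl oxidation level. Hydrogenolysis of the aldehyde of 2 (H2, Pd/C, AcOH) gives 4-methylpyrogallol F1, a more nucleophilic partner. The same periodate annulation with 1 should give the 7-methylbenzotropolone F2. Benzylation as in step 2 gives the pentabenzyl ether F3, and carbonate formation as in step 3 gives the 7-methyl carbonate F4. Oxidation with SeO2 in dioxane of the methyl group, which is vinylogously activated by the tropone carbonyl, then returns to the route at 6.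

Step 7. The unactivated terminal epoxide may be opened too slowly. The activated epoxide may then divert to 5-exo attack, hydride shift or solvolysis, or the aryloxy group at A-C2 may be lost. The fallback reverses the order of the two bond formations and sets out from 9. Phenol 10 is C-alkylated ortho to its hydroxyl by the terminal epoxide carbon (intermolecular Friedel–Crafts opening, HFIP or BF3·OEt2), giving the (1S,2R)-triol F5. Intramolecular Mitsunobu etherification (PPh3, DIAD) then closes O1–C2 of chroman A with inversion at the benzylic carbon and returns to the route at 12. This path also avoids the intermolecular displacement of step 6, but it depends on the benzylic hydroxyl being displaced in preference to the neighbouring one.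

Step 5. Terminal vinyl carbinols are the slowest substrates for the titanium–tartrate epoxidation, and the neighbouring tropolone ether can chelate titanium, so conversion and discrimination between the carbinol epimers may both suffer. The fallback sets the carbinol centre by reduction and sets out from 8. MnO2 oxidation of both epimers gives the vinyl ketone F6. Corey–Bakshi–Shibata reduction with the (S)-B-methyl oxazaborolidine derived from diphenylprolinol and catecholborane should give the (R)-allylic alcohol F7. Hydroxyl-directed epoxidation with VO(acac)2 and t-BuOOH, which favours the erythro product for such carbinols, returns to the route at 9.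

**Further compounds**
F1 | step 1 | 4-methylpyrogallol (4-methylbenzene-1,2,3-triol) | Cc1ccc(O)c(O)c1O
F2 | step 1 | 3,4,6-trihydroxy-7-methyl-1-[(2R,3R)-3,5,7-trihydroxychroman-2-yl]-5H-benzo[7]annulen-5-one | Cc1ccc2c([C@H]3Oc4cc(O)cc(O)c4C[C@H]3O)cc(O)c(O)c2c(=O)c1O
F3 | step 1 | 3,4,6-tris(benzyloxy)-1-[(2R,3R)-5,7-bis(benzyloxy)-3-hydroxychroman-2-yl]-7-methyl-5H-benzo[7]annulen-5-one | Cc1ccc2c([C@H]3Oc4cc(OCc5ccccc5)cc(OCc5ccccc5)c4C[C@H]3O)cc(OCc5ccccc5)c(OCc5ccccc5)c2c(=O)c1OCc5ccccc5
F4 | step 1 | benzyl (2R,3R)-5,7-bis(benzyloxy)-2-[3,4,6-tris(benzyloxy)-7-methyl-5-oxo-5H-benzo[7]annulen-1-yl]chroman-3-yl carbonate | Cc1ccc2c([C@H]3Oc4cc(OCc5ccccc5)cc(OCc5ccccc5)c4C[C@H]3OC(=O)OCc5ccccc5)cc(OCc5ccccc5)c(OCc5ccccc5)c2c(=O)c1OCc5ccccc5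
F5 | step 7 | (1S,2R)-3-[2,4-bis(benzyloxy)-6-hydroxyphenyl]-1-(C7-benzotropolonyl)propane-1,2-diol, remainder as in 9 | O[C@H]([C@H](O)Cc1c(O)cc(OCc5ccccc5)cc1OCc5ccccc5)c1ccc2c([C@H]3Oc4cc(OCc5ccccc5)cc(OCc5ccccc5)c4C[C@H]3OC(=O)OCc5ccccc5)cc(OCc5ccccc5)c(OCc5ccccc5)c2c(=O)c1OCc5ccccc5
F6 | step 5 | vinyl ketone, 8 with C7–C(=O)CH=CH2 | C=CC(=O)c1ccc2c([C@H]3Oc4cc(OCc5ccccc5)cc(OCc5ccccc5)c4C[C@H]3OC(=O)OCc5ccccc5)cc(OCc5ccccc5)c(OCc5ccccc5)c2c(=O)c1OCc5ccccc5
F7 | step 5 | (R)-carbinol epimer of allylic alcohol 8 | C=C[C@@H](O)c1ccc2c([C@H]3Oc4cc(OCc5ccccc5)cc(OCc5ccccc5)c4C[C@H]3OC(=O)OCc5ccccc5)cc(OCc5ccccc5)c(OCc5ccccc5)c2c(=O)c1OCc5ccccc5
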